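(The numbers in the tables are simulated for an exercise.)

Read at 4.0 min, dusk and dawn set two chemists against each other, and each argues from the earlier runs.

in all of them: free catalyst 0.1 mol%

| charge | substrate | partner | remark | time |
|---|---|---|---|---|
| east | 20 mM | 0.13 equiv | run made earlier |  |
| south-west | 20 mM | 0.31 equiv | run made earlier |  |
| north-west | 20 mM | 0.78 equiv | run made earlier |  |
| north-east | 39 mM | 0.70 equiv | run made earlier |  |
| dusk | 40 mM | 0.170 equiv |  | 4.0 min |
| dawn | 20 mM | 0.700 equiv |  | 4.0 min |

- east (time / min: target / %, substrate / %): 0.250: 3, 97; 0.417: 8, 91; 0.833: 9, 93; 1.33: 14, 88; 3.00: 10, 87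
- south-west (time / min: target / %, substrate / %): 0.500: 10, 89; 1.00: 17, 78; 1.50: 23, 77; 2.50: 30, 74; 3.00: 25, 70
- north-west (time / min: target / %, substrate / %): 0.250: 6, 93; 0.417: 11, 87; 0.833: 19, 82; 1.33: 27, 69; 3.00: 51, 52
- north-east (time / min: target / %, substrate / %): 0.250: 10, 87; 0.417: 13, 82; 0.833: 30, 66; 1.33: 43, 54; 3.00: 62, 34

(readings scatter by 2 percentage points)

- what was read earlier has a scatter of 2 percentage points, one standard deviation
- a reading or a percentage of target counts all its forms, free or not
- where the amount of substrate changes, what is given in equivalents or mol% on it follows

1. the flask that ends with the higher amount of target, in percent of the substrate charged, or "neither" when 2 percentage points or less lies between them (dusk / dawn / neither)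
2. final target, as a percentage of the substrate charged, in dusk
3. final target, as a percentage of the substrate charged, in dawn

The first holds that partner is the limiting reagent and that target ends at the equivalents charged. The east run stalls near 14% on 0.13 equiv, the south-west run near 30% on 0.31 equiv, so she expects 0.170 equiv in dusk and 0.700 equiv in dawn.

The second objects that 4.0 min is short. Dawn differs from the north-west run in little but a partner charge of 0.78 equiv, and that run's target read 51% at its last reading, under that charge. He therefore freezes the catalyst's strength and treats substrate as a pseudo-first-order decay. From 52% of the substrate at 3.00 min he reads k = 0.218 min⁻¹. Held constant, k gives 58.2% of the substrate consumed in dawn; he calls this the reach, the share of substrate that a frozen constant can take by the time of reading. A flask should end at the smaller of reach and partner charge. Dawn's reach is less than its charge, so time stops dawn first. In dusk the north-east run's early decay, 0.463 min⁻¹, gives a reach of 84.3%, more than the 0.170 equiv charged, so there he agrees with her.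

The forecast stands nearer to him: 17% in dusk, 58% in dawn, dawn ahead. It comes to its dawn figure by another road, from about 62% and then “Allowing for slowing at low partner”.

The flasks give 15.2% in dusk and 54.1% in dawn, so dawn ends higher.

    partner + catalyst intermediate A ⇌ catalyst intermediate B (K = 2400 L mol⁻¹, k = 14000 L mol⁻¹ s⁻¹)
    free catalyst + target → free catalyst + over-reaction product (k = 18.9 L mol⁻¹ s⁻¹)
    substrate + free catalyst ⇌ catalyst intermediate A (K = 16.0 L mol⁻¹, k = 278 L mol⁻¹ s⁻¹)
    free catalyst + target ⇌ idle complex (K = 22.0 L mol⁻¹, k = 1.00 L mol⁻¹ s⁻¹)
    catalyst intermediate B → free catalyst + target (k = 34.9 s⁻¹)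
    partner → decomposed reagent (k = 5.43 × 10⁻⁴ s⁻¹)

At the reading dawn holds 13.2% of its partner free and 43.4% of its substrate, against the 41.8% the reach left, and 2.40% stands as over-reaction product beside the target. The first chemist's rule has its ground in dusk, whose charge lies under its reach and whose partner stands at 0%. For the neighbour of dawn charged with 0.420 equiv of partner, the same k gives the reach of 58.2%, which exceeds that charge, so the reckoning puts its target near the charge. Its partner falls to 0.655% of its charge, its substrate stands at 59.9%, and its target ends at 38.2%, less than the 58% forecast for dawn.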